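**Retrosynthetic overview**
1. The C11(OH)(CH2OAc)2 side chain is traced back to an isopropenyl group (allylic hydroxylation, dihydroxylation, acetylation), which leaves a 1αH,5αH-guai-11-ene-4α,6α,10α-triol.
2. The strategy rests on the C1–C5 fusion bond of the hydroazulene and the two tertiary carbinols C4 and C10 beside it, both hydroxyls cis to H1 and H5. Cutting C1–C5 together with C10–OH gives a trans-4,5-epoxycyclodec-1(10)E-ene (germacrane) and water.
3. The oxirane comes from the C4=C5 alkene under direction by the C6 hydroxyl. The ten-membered ring is cut at C6–C7 to 12-bromofarnesal (enal plus allylic bromide), made from (2E,6E)-farnesol.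
4. Ring order: ten-membered carbocycle first, oxirane second, then one transannular C–C bond turns the macrocycle into the cyclopentane and the cycloheptane at once.

Key step: step 9

Remark on the chemistry: the sense of induction of a chromium-bound chiral ligand cannot be predicted for this ring closure, so the ligand antipode that gives the (6R,7S) alcohol is assumed to be found by trial.

**Route**

Step 1
Reactants: 1 (2E,6E)-farnesol
Product: 2 (2E,6E)-farnesyl acetate
Conditions: Ac2O, pyridine, DMAP (cat.), CH2Cl2, 0 °C → rt
Reagents that add atoms: acetic anhydride, CC(=O)OC(C)=O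
Why: Routine O-acetylation masks the primary allylic alcohol and makes the C2=C3 alkene less prone to the allylic oxidation that follows.

Step 2
Reactants: 2 (2E,6E)-farnesyl acetate
Product: 3 (2E,6E,10E)-12-hydroxyfarnesyl acetate
Conditions: SeO2 (5 mol%), salicylic acid (10 mol%), t-BuOOH (70% aq., 3 equiv), CH2Cl2, 0 °C → rt, stopped at partial conversion, 2 recycled
Reagents that add atoms: tert-butyl hydroperoxide, CC(C)(C)OO (terminal oxidant; its oxygen is relayed by the catalyst SeO2, O=[Se]=O)
Why: The ene/[2,3]-sigmatropic sequence of SeO2 (Riley-type allylic hydroxylation) should attack the electron-rich terminal trisubstituted alkene at its (E)-methyl group and give the 10E primary allylic alcohol.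

Step 3
Reactants: 3 (2E,6E,10E)-12-hydroxyfarnesyl acetate
Product: 4 (2E,6E,10E)-12-bromofarnesyl acetate
Conditions: CBr4 (1.2 equiv), PPh3 (1.25 equiv), CH2Cl2, −20 → 0 °C
Reagents that add atoms: carbon tetrabromide, BrC(Br)(Br)Br
Why: In this Appel reaction bromide displaces the alkoxyphosphonium group at the primary carbon without allylic shift, and the allylic acetate is not touched.

Step 4
Reactants: 4 (2E,6E,10E)-12-bromofarnesyl acetate
Product: 5 (2E,6E,10E)-12-bromofarnesol
Conditions: i-Bu2AlH (DIBAL-H, 2.3 equiv), CH2Cl2, −78 °C; aq. KNaC4H4O6 work-up, cold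
Reagents that add atoms: none
Why: Reductive cleavage of the acetate by the aluminium hydride at −78 °C avoids the alkoxide or carbonate nucleophiles of a solvolytic deacetylation, which would displace the allylic bromide, while the bromide itself is inert to the hydride at this temperature.

Step 5
Reactants: 5 (2E,6E,10E)-12-bromofarnesol
Product: 6 (2E,6E,10E)-12-bromofarnesal
Conditions: MnO2 (activated, 20 equiv), CH2Cl2, rt; filtered and used at once
Reagents that add atoms: none
Why: MnO2 oxidises only the allylic alcohol, should give the (2E)-enal without geometric isomerisation, and leaves the allylic bromide alone.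

Step 6
Reactants: 6 (2E,6E,10E)-12-bromofarnesal
Product: 8 (6R,7S)-germacra-1(10)E,4E,11-trien-6-ol, via allylchromium dichloride 7 (not isolated)
Conditions: CrCl2 (4 equiv), N-[2-(4-isopropyl-4,5-dihydrooxazol-2-yl)-6-methylphenyl]methanesulfonamide (single enantiomer, 4.4 equiv), Et3N (4.4 equiv), THF, rt, 1 h; then 6 by syringe pump over 12 h to 2 mM, 0 °C → rt; aq. KNaC4H4O6/NaHCO3 work-up, no acid, product kept below 25 °C
Reagents that add atoms: none
Why: Proposed new method: two equivalents of divalent chromium convert the allylic bromide into the (E)-σ-allylchromium species 7, which adds through its γ-carbon (farnesane C10, the future C7) to the chromium-bound aldehyde in a closed six-membered chair and so forms C6–C7 and the ten-membered ring; the chair with both tether carbons equatorial gives the 6,7-anti pair (hydroxyl and isopropenyl trans on the ring), and the sulfonamide–oxazoline ligand on chromium selects the aldehyde face and hence the absolute configuration; the closest known reactions are the ligand-controlled asymmetric Nozaki–Hiyama allylation of aldehydes by allyl halides between two molecules and the ligand-free CrCl2 closure of ω-haloallyl farnesal-type enals to germacranes, and only their combination in a medium-ring closure is untested.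

Step 7
Reactants: 8 (6R,7S)-germacra-1(10)E,4E,11-trien-6-ol
Product: 9 (4R,5R,6S,7S)-4,5-epoxygermacra-1(10)E,11-dien-6-ol (trans-oxirane, threo to O6)
Conditions: VO(acac)2 (5 mol%), t-BuOOH (1.3 equiv, in decane), CH2Cl2, 0 °C; aq. Na2S2O3/NaHCO3
Reagents that add atoms: tert-butyl hydroperoxide, CC(C)(C)OO
Why: Hydroxyl-directed epoxidation through a vanadium alkoxide–peroxide complex reaches only the allylic C4=C5 bond; because C15 is cis to C6 the carbinol hydrogen eclipses the alkene (A1,3 control) and the macrocycle exposes only the outward face on the side of O6, so the threo (4R,5R) epoxide should form while the stereochemistry at C6 and C7 is untouched.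

Step 8
Reactants: 9 (4R,5R,6S,7S)-4,5-epoxygermacra-1(10)E,11-dien-6-ol
Product: 10 6-O-tert-butyldimethylsilyl ether of 9
Conditions: TBSOTf (1.3 equiv), 2,6-lutidine (3 equiv), CH2Cl2, −78 °C; NaHCO3 quench at −78 °C
Reagents that add atoms: tert-butyldimethylsilyl triflate, CC(C)(C)[Si](C)(C)OS(=O)(=O)C(F)(F)F
Why: Silyl triflate silylation of the hindered secondary alcohol is fast at −78 °C, the excess lutidine keeps the medium basic so the oxirane is not activated, and the resulting ether can neither open the epoxide nor capture a cation in the next step.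

Step 9
Reactants: 10 6-O-TBS-(4R,5R,6S,7S)-4,5-epoxygermacra-1(10)E,11-dien-6-ol
Product: 11 6-O-TBS-1αH,5αH,7αH-guai-11-ene-4α,6α,10α-triol (4- and 10-hydroxyls free)
Conditions: p-TsOH·H2O (0.1 equiv), acetone/H2O 3:1, 0 °C; NaHCO3 quench
Reagents that add atoms: water, O
Why: Protonation of the oxirane lets the C1=C10 π bond, which the crossed conformer of the (E)-cyclodecene holds directly behind C5, displace the C5–O bond from inside the ring while water adds to the developing C10 cation; this is the acid-promoted transannular cyclisation of 4,5-epoxygermacr-1(10)-enes to cis-fused 4-hydroxyguaianes, run here so that hydration and not proton loss ends it. The cyclopentane (C1–C5) closes exo with respect to the alkene (C10 stays outside it) with both oxirane carbons inside it, and the cycloheptane is the remainder of the macrocycle, closed endo with respect to the alkene with C4 left outside. C4 keeps its C–O bond and therefore its configuration, C5 is inverted by the backside C–C bond formation, the cis fusion (H1 and H5 on one face) follows from the crossed conformer with both ring methyls on the same face, which the equatorial C6 silyloxy and C7 isopropenyl groups fix, and C10 is set by anti addition of C5 and water across the E alkene, which places 10-OH cis to H1. The step needs carbon and not water to open the epoxide, and hydration and not elimination or ether formation at C10: the transannular contact makes the C–C closure effectively intramolecular, the water-rich medium intercepts the tertiary cation on its open face, the silyl ether keeps O6 from acting as a nucleophile, and the 1,1-disubstituted side-chain alkene is not protonated by dilute acid at 0 °C.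

Step 10
Reactants: 11 6-O-TBS-1αH,5αH,7αH-guai-11-ene-4α,6α,10α-triol
Product: 12 6-O-TBS-1αH,5αH,7αH-guai-11(13)-ene-4α,6α,10α,12-tetrol (side chain CH2=C(CH2OH)–)
Conditions: SeO2 (0.3 equiv), t-BuOOH (3 equiv, in decane), CH2Cl2, 0 °C → rt, stopped at partial conversion, 11 recycled
Reagents that add atoms: tert-butyl hydroperoxide, CC(C)(C)OO (oxygen relayed by the catalyst SeO2, O=[Se]=O)
Why: The isopropenyl group is the only alkene left, and the SeO2 ene/[2,3] sequence prefers its methyl hydrogens to the hindered tertiary C7–H, so the 2-substituted allylic alcohol should form with C7 unchanged.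

Step 11
Reactants: 12 6-O-TBS-1αH,5αH,7αH-guai-11(13)-ene-4α,6α,10α,12-tetrol
Product: 13 6-O-TBS-1αH,5αH,7αH-guaiane-4α,6α,10α,11,12,13-hexol
Conditions: OsO4 (2 mol%), NMO (1.5 equiv), acetone/H2O 4:1, rt; aq. Na2SO3
Reagents that add atoms: N-methylmorpholine N-oxide, C[N+]1([O-])CCOCC1 (oxygen relayed by OsO4, O=[Os](=O)(=O)=O); water, O
Why: Catalytic osmium dihydroxylation (Upjohn conditions) of the single alkene turns C11 into C(OH)(CH2OH)2, which carries two identical arms, so no stereocentre arises and the face of attack does not matter.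

Step 12
Reactants: 13 6-O-TBS-1αH,5αH,7αH-guaiane-4α,6α,10α,11,12,13-hexol
Product: 14 6-O-TBS-1αH,5αH,7αH-guaiane-4α,6α,10α,11,12,13-hexol 12,13-diacetate
Conditions: Ac2O (2.3 equiv), pyridine, CH2Cl2, 0 °C, no DMAP
Reagents that add atoms: acetic anhydride, CC(=O)OC(C)=O
Why: Without an acyl-transfer catalyst only the two primary hydroxyls are acetylated, the three tertiary hydroxyls being inert and O6 silylated.

Step 13
Reactants: 14 6-O-TBS-1αH,5αH,7αH-guaiane-4α,6α,10α,11,12,13-hexol 12,13-diacetate
Product: 15 (1R,4R,5S,6S,7R,10R)-1αH,5αH,7αH-guaiane-4α,6α,10α,11,12,13-hexol 12,13-diacetate (CNP0179913.1)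
Conditions: HF·pyridine, excess pyridine, THF, 0 °C → rt; aq. NaHCO3
Reagents that add atoms: none
Why: Fluoride cleaves the Si–O bond, and the pyridine buffer keeps the medium too weakly acidic to ionise the tertiary carbinols and too weakly basic to move or remove the acetates.

**Compound list**
1 | (2E,6E)-farnesol | CC(C)=CCC/C(C)=C/CC/C(C)=C/CO | starting material
2 | (2E,6E)-farnesyl acetate | CC(C)=CCC/C(C)=C/CC/C(C)=C/COC(C)=O | intermediate
3 | (2E,6E,10E)-12-hydroxyfarnesyl acetate | OC/C(C)=C/CC/C(C)=C/CC/C(C)=C/COC(C)=O | intermediate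
4 | (2E,6E,10E)-12-bromofarnesyl acetate | BrC/C(C)=C/CC/C(C)=C/CC/C(C)=C/COC(C)=O | intermediate
5 | (2E,6E,10E)-12-bromofarnesol | BrC/C(C)=C/CC/C(C)=C/CC/C(C)=C/CO | intermediate
6 | (2E,6E,10E)-12-bromofarnesal | BrC/C(C)=C/CC/C(C)=C/CC/C(C)=C/C=O | intermediate
7 | (2E,6E,10E)-12-(dichlorochromio)farnesal, the σ-allylchromium species (drawn without the sulfonamide ligand and THF) | Cl[Cr](Cl)C/C(C)=C/CC/C(C)=C/CC/C(C)=C/C=O | intermediate
8 | (6R,7S)-germacra-1(10)E,4E,11-trien-6-ol (6-OH and 7-isopropenyl trans) | C=C(C)[C@@H]1CC/C(C)=C/CC/C(C)=C/[C@H]1O | intermediate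
9 | (4R,5R,6S,7S)-4,5-epoxygermacra-1(10)E,11-dien-6-ol | C=C(C)[C@@H]1CC/C(C)=C/CC[C@@]2(C)O[C@@H]2[C@H]1O | intermediate
10 | 6-O-TBS ether of 9 | C=C(C)[C@@H]1CC/C(C)=C/CC[C@@]2(C)O[C@@H]2[C@H]1O[Si](C)(C)C(C)(C)C | intermediate
11 | 6-O-TBS-1αH,5αH,7αH-guai-11-ene-4α,6α,10α-triol | C=C(C)[C@@H]1CC[C@@](C)(O)[C@@H]2CC[C@@](C)(O)[C@@H]2[C@H]1O[Si](C)(C)C(C)(C)C | intermediate
12 | 6-O-TBS-1αH,5αH,7αH-guai-11(13)-ene-4α,6α,10α,12-tetrol | C=C(CO)[C@@H]1CC[C@@](C)(O)[C@@H]2CC[C@@](C)(O)[C@@H]2[C@H]1O[Si](C)(C)C(C)(C)C | intermediate
13 | 6-O-TBS-1αH,5αH,7αH-guaiane-4α,6α,10α,11,12,13-hexol | OCC(O)(CO)[C@@H]1CC[C@@](C)(O)[C@@H]2CC[C@@](C)(O)[C@@H]2[C@H]1O[Si](C)(C)C(C)(C)C | intermediate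
14 | 6-O-TBS-1αH,5αH,7αH-guaiane-4α,6α,10α,11,12,13-hexol 12,13-diacetate | CC(=O)OCC(O)(COC(C)=O)[C@@H]1CC[C@@](C)(O)[C@@H]2CC[C@@](C)(O)[C@@H]2[C@H]1O[Si](C)(C)C(C)(C)C | intermediate
15 | (1R,4R,5S,6S,7R,10R)-1αH,5αH,7αH-guaiane-4α,6α,10α,11,12,13-hexol 12,13-diacetate (CNP0179913.1) | CC(=O)OCC(O)(COC(C)=O)[C@@H]1CC[C@@](C)(O)[C@@H]2CC[C@@](C)(O)[C@@H]2[C@H]1O | target

Total step count: 13
Longest linear sequence: 13 steps (1 → 15)

**Steps most likely to fail**

Step 6 (the labelled step). The ligand may discriminate the aldehyde faces poorly in the constrained medium-ring transition state, and intermolecular coupling may compete with ring closure. The fallback gives up catalyst control for resolution; it sets out from 6 and comes back at 8. Ligand-free CrCl2 in THF at high dilution closes the ring through the same allylchromium 7 to the racemic trans alcohol, which is 8 together with its antipode (6S,7R)-germacra-1(10)E,4E,11-trien-6-ol F1. The mixture is esterified with (S)-O-methylmandelic acid (DCC, DMAP, CH2Cl2, 0 °C) to the (S)-O-methylmandelate of 8 F2 and the (S)-O-methylmandelate of the antipode F3. These diastereomers are separated by chromatography on base-washed silica. K2CO3 in MeOH at 0 °C then releases enantiopure 8 from F2.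

Step 9. Proton loss from the C10 cation, or direct hydrolysis of the oxirane by water, may outrun the hydration-terminated transannular closure, and the silyl ether may be lost in the aqueous acid. The fallback separates ring closure from introduction of the C10 oxygen; it sets out from 10 and comes back at 11. Anhydrous Et2AlCl (CH2Cl2, −78 °C), a Lewis acid that carries its own base, should cyclise 10 with loss of a C14 proton to 6-O-TBS-1αH,5αH-guaia-10(14),11-dien-4α-ol F4. The free 4α-hydroxyl then directs VO(acac)2/t-BuOOH to the α face of the C10=C14 bond only, the isopropenyl group having no free hydroxyl within reach, to give the 10α,14-epoxide F5. LiAlH4 (THF, 0 °C) opens F5 at its CH2 terminus to the 10α-carbinol 11.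

Step 10. Over-oxidation to the enal, competing hydrogen abstraction at the C7 methine and sluggish conversion in the presence of two free tertiary alcohols may erode the allylic hydroxylation. The fallback replaces the ene oxidation by epoxidation and base-promoted isomerisation; it sets out from 11 and comes back at 12. mCPBA (NaHCO3, CH2Cl2, 0 °C) epoxidises the only alkene to the 11,12-epoxide F6, formed as both C11 epimers, which converge. Diethylaluminium 2,2,6,6-tetramethylpiperidide, Et2Al(NC9H18), in excess (toluene, 0 °C) removes a methyl proton and opens the oxirane to the allylic alcohol 12.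

**Further compounds**
F1 | step 6 | (6S,7R)-germacra-1(10)E,4E,11-trien-6-ol (antipode of 8) | C=C(C)[C@H]1CC/C(C)=C/CC/C(C)=C/[C@@H]1O
F2 | step 6 | (S)-O-methylmandelate of 8 | C=C(C)[C@@H]1CC/C(C)=C/CC/C(C)=C/[C@H]1OC(=O)[C@@H](OC)c1ccccc1
F3 | step 6 | (S)-O-methylmandelate of F1 | C=C(C)[C@H]1CC/C(C)=C/CC/C(C)=C/[C@@H]1OC(=O)[C@@H](OC)c1ccccc1
F4 | step 9 | 6-O-TBS-1αH,5αH-guaia-10(14),11-dien-4α-ol | C=C(C)[C@@H]1CCC(=C)[C@@H]2CC[C@@](C)(O)[C@@H]2[C@H]1O[Si](C)(C)C(C)(C)C
F5 | step 9 | 6-O-TBS-10α,14-epoxy-1αH,5αH-guai-11-en-4α-ol | C=C(C)[C@@H]1CC[C@]3(CO3)[C@@H]2CC[C@@](C)(O)[C@@H]2[C@H]1O[Si](C)(C)C(C)(C)C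
F6 | step 10 | 6-O-TBS-11,12-epoxy-1αH,5αH,7αH-guaiane-4α,10α-diol (both C11 epimers) | CC3(CO3)[C@@H]1CC[C@@](C)(O)[C@@H]2CC[C@@](C)(O)[C@@H]2[C@H]1O[Si](C)(C)C(C)(C)C
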